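## Structural features

The target is an isoflavone: a 4H-chromen-4-one (benzo ring A fused to pyranone ring C) with a free hydroxyl on C7 and an aryl group on C3. That aryl group (ring B) is the benzo ring of a 2,2-dimethyl-2H-chromene (pyran ring D). Chromone positions carry plain numbers (O1, C2, C3, C4, C4a to C8a); chromene positions carry their own numbers with a prime (O1', C2', C3', C4', C4a' to C8a'). Ring B is joined to C3 through C6' and bears a methoxy group on C8', next to the pyran oxygen O1'. There is no stereocentre and no stereogenic alkene, so the problem is one of regiochemistry and functional-group tolerance only. The fragile sites are three: the C3'=C4' styrenyl alkene of ring D, which strong acid would protonate to an oxygen-stabilised benzylic cation; C2 of the pyranone, which hydroxide or alkoxide can open; and the aryl methyl ether, which forbids any unselective ether cleavage. The real difficulty is to close ring C with the aryl group on C3 and the hydroxyl on C7 (not C5), while ring B carries a dimethylpyran that does not tolerate the acid needed for such a closure. The key step exploits the fact that C4a of ring A is para to the C7 oxygen and ortho to O1: in a 3-oxygenated aryl vinyl ether this is the most accessible nucleophilic carbon, so an acyl cation tethered through O1–C2=C3 closes ring C there by forming C4–C4a.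

## Logic of the disconnections

13 to 12: the C3'=C4' double bond of ring D is taken back to CH2–CH2 (the C–H bonds on C3' and C4' are restored). The alkene is the only part of 13 that cannot pass through a strongly acidic ring closure; without it ring B is an ordinary dialkoxyarene. The gain is an acid-proof intermediate. The demand is a final dehydrogenation that removes hydride from benzylic C4' only and leaves the phenol and the pyranone alone.

12 to 10 (through 11): the C4–C4a bond is cut. This opens ring C to an aryl vinyl ether carrying a carboxylic acid, and it places the new bond where ring A is most nucleophilic. The gain is one ring and one skeletal bond, leaving two arenes linked by a three-carbon O–CH=C–CO2H bridge. The demand is threefold: the acid must reach the ring (E to Z equilibration), attack must occur para to the free hydroxyl and not between the two oxygens, and everything else must tolerate the acid.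

10 to 9: the two acyl–oxygen bonds (methyl ester, aryl benzoate) are re-formed. The acid and the phenol are needed free only for the closure; earlier the ester serves as the enolate precursor and the benzoate masks one resorcinol oxygen. The gain is a neutral, easily handled diester. The demand is one hydrolysis that frees both groups without attack at the β-carbon of the vinylogous carbonate.

9 to 7 and 8: the bond between the vinylic carbon (future C2) and the aryl ether oxygen (future O1) is cut. That carbon is the β-carbon of an acrylate and is electrophilic once it carries a sulfonate; 8 brings ring A with one oxygen already differentiated. The gain is two fragments of similar size, one of them purchased. The demand is that addition–elimination at carbon outruns attack at sulfur, and that the benzoate stays where it is.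

7 to 6 to 4 and 5: the O–S bond of the enol sulfonate and then the bond between the α-carbon (future C3) and the formyl carbon (future C2) are cut. The α-carbon of an arylacetate is nucleophilic and 5 is a non-enolisable one-carbon electrophile. The gain is that the three-carbon bridge shrinks to an arylacetic ester. The demand is a Claisen condensation driven by deprotonation of its product, and sulfonylation on oxygen, not on carbon.

4 to 1 and 2 (through 3): the C4'–C4a' and O1'–C2' bonds of ring D are cut. The phenol oxygen and its free ortho carbon act as a 1,3-dinucleophile and protonated 2 as a 1,3-dielectrophile. The gain is two purchased materials. The demand is alkylation ortho to the hydroxyl, not para to the methoxy group, followed by ring closure at the tertiary carbon.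

## Other disconnections considered

Alternative 1: The cut removes C3–C4 and O1–C2 of ring C together. It leads back to 2-hydroxy-4-(methoxymethoxy)benzaldehyde A1 and the aryl silyl alkyne [(8-methoxy-2,2-dimethyl-2H-chromen-6-yl)ethynyl]trimethylsilane A2.
- Forward step: [Cp*RhCl2]2, ionised by AgSbF6, would bind the phenoxide of A1, cleave the aldehyde C–H bond to an acyl–rhodium species, insert A2 and close the C–O bond by reductive elimination. Cu(OAc)2 would return monovalent rhodium to the trivalent state. The product would be the 2-silyl isoflavone A3; desilylation with fluoride and removal of the methoxymethyl group would then lead to 13.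
- In its favour: two bonds and ring C form in one convergent operation. The carbonyl position on ring A is fixed by the aldehyde carbon, so no ortho/para question arises; on this point it is better than the chosen plan. Ring D travels as the finished chromene under non-protic conditions, so no saturation–dehydrogenation detour is needed; again better.
- Against it here: the aryl group lands on C3 only if the silyl group steers the insertion as expected. The electron-rich C3'=C4' alkene of A2 is a second π-donor for the cationic rhodium and for the silver salt. The acyl–rhodium intermediate can lose CO before insertion. The acetal must later be cleaved with acid in the presence of the chromene. A2 needs about three steps of its own.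
- Comparison: on mechanism the chosen plan relies on an electrophilic aromatic substitution whose selectivity is innate to the substrate; the alternative relies on ligand-controlled organometallic steps with more ways to go astray. On step economy the two are about equal in total operations (roughly seven), and the alternative has the shorter longest linear sequence, so there it is the equal or slightly the better.

Alternative 2: All three bonds of ring C that are not part of the starting arenes are cut (C4–C4a, C2–C3, O1–C2). This gives resorcinol A4, homovanillic acid A5 and a one-carbon unit from DMF.
- Forward step: A4 would be C-acylated by A5 in BF3·OEt2 to the deoxybenzoin A6, 1-(2,4-dihydroxyphenyl)-2-(4-hydroxy-3-methoxyphenyl)ethan-1-one. DMF and CH3SO2Cl added to the same pot would formylate the benzylic carbon through an iminium reagent, and the ortho hydroxyl would close ring C to give 7-hydroxy-3-(4-hydroxy-3-methoxyphenyl)-4H-chromen-4-one A7.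
- In its favour: C4–C4a is formed by the same kind of Friedel–Crafts acylation, at the same carbon of a resorcinol nucleus, as in the chosen plan, so on regiochemical grounds the two are equal. No protecting group is needed, and ring C is built in one pot where the chosen plan spends steps 2 to 6; this is clearly better.
- Against it here: A7 lacks ring D and has two free phenols that must be told apart before a dimethylpyran can be annulated on ring B. The alternative therefore solves ring C only, and its value depends on what follows; alternative 3 is the natural continuation.
- Comparison: on structure, the chosen plan brings ring D in at the first step and differentiates the ring A oxygens with a purchased monobenzoate, whereas the alternative postpones both problems. On mechanism, both use resorcinol nucleophilicity; the alternative makes the C–C bond first (intermolecular) and the C–O bond last, the reverse of the chosen order. On step economy, joined to alternative 3 it would reach 13 in about five steps against seven: better.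

Alternative 3: The cut is made in ring D, at the bond between C4a' (the ring B carbon ortho to the ether oxygen) and C4'; the O1'–C2' bond is formally broken and re-made. This leads back to the tertiary propargyl aryl ether A8, 7-(methoxymethoxy)-3-[3-methoxy-4-(2-methylbut-3-yn-2-yloxy)phenyl]-4H-chromen-4-one.
- Forward step: heating A8 in N,N-diethylaniline would trigger an aryl propargyl Claisen rearrangement to the only free ortho carbon, then enolisation, a 1,5-hydrogen shift and an oxa-6π electrocyclisation. The product would be the chromene A9, 7-(methoxymethoxy)-3-(8-methoxy-2,2-dimethyl-2H-chromen-6-yl)-4H-chromen-4-one; mild acid would then free the 7-hydroxyl to give 13.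
- In its favour: the position of ring D is fixed by connectivity, because the other ortho carbon carries the methoxy group. This is better than step 1 of the chosen plan, which needs the hydroxyl to outdirect the methoxy group in an electrophilic alkylation. Ring D is formed directly at the alkene oxidation level, so the final dehydrogenation disappears: better. The neutral medium suits the pyranone.
- Against it here: the temperature is near 200 °C. A tertiary propargyl ether on a phenol flanked by a methoxy group may form slowly, in competition with elimination of the alkylating agent. A8 presupposes that the ring A hydroxyl of A7 has been protected selectively in the presence of the ring B hydroxyl. The acetal must be removed with acid from a molecule that now contains the chromene.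
- Comparison: on structure, the chosen plan builds ring D first (saturated) and ring C last, the alternative the reverse. On mechanism, a pericyclic cascade with regiochemistry set by connectivity is the more predictable of the two. The chosen plan keeps every step at or below about 100 °C and never has to distinguish two phenols. On step economy the alternative is better (about five steps from A4 and A5 through A7, against seven).

Key step: step 6

Remark: methyl homovanillate 1 is taken as a catalogue compound; the acrylates 7, 9 and 10 are written as E isomers, and any Z component would converge in step 6.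

## Route

Step 1
Reactants: 1 methyl homovanillate (methyl 2-(4-hydroxy-3-methoxyphenyl)acetate); 2 isoprene
Product: 4 methyl 2-(8-methoxy-2,2-dimethylchroman-6-yl)acetate, via ortho-prenylphenol 3 (not isolated)
Conditions: isoprene (1.5 equiv, slow addition), Amberlyst 15, THF–heptane, 65 °C, sealed tube
Reagents that add atoms: none
Why: Brønsted-acid-catalysed phenol–isoprene chroman annulation: Friedel–Crafts prenylation ortho to the hydroxyl gives 3, whose phenol oxygen then adds to the more substituted alkene carbon to close ring D. The para position is blocked, the hydroxyl is the stronger director, and only the ortho adduct is removed irreversibly by ring closure.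

Step 2
Reactants: 4 methyl 2-(8-methoxy-2,2-dimethylchroman-6-yl)acetate; 5 methyl formate
Product: 6 methyl (Z)-3-hydroxy-2-(8-methoxy-2,2-dimethylchroman-6-yl)acrylate (enol tautomer of the α-formyl ester)
Conditions: NaH (2.2 equiv), HCO2Me (8 equiv), THF, 0 °C to rt; then 1 M HCl, 0 °C
Reagents that add atoms: none
Why: Crossed Claisen condensation (formylation): methyl formate cannot enolise and the arylacetate α-protons are acidic enough for NaH. The equilibrium is pulled over because the product is the strongest acid in the flask and is held as its salt until the acidic quench.

Step 3
Reactants: 6 methyl (Z)-3-hydroxy-2-(8-methoxy-2,2-dimethylchroman-6-yl)acrylate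
Product: 7 methyl (E)-2-(8-methoxy-2,2-dimethylchroman-6-yl)-3-(tosyloxy)acrylate
Conditions: TsCl (1.3 equiv), N-methylimidazole (1.3 equiv), Et3N (1.5 equiv), CH2Cl2, 0 °C
Reagents that add atoms: p-toluenesulfonyl chloride, Cc1ccc(cc1)S(=O)(=O)Cl
Why: O-Sulfonylation of the enol by the N-sulfonylimidazolium salt formed from TsCl and N-methylimidazole; the non-chelating amine base should favour the E enol sulfonate. The geometry is not critical, since step 4 is an addition–elimination and step 6 erases it.

Step 4
Reactants: 7 methyl (E)-2-(8-methoxy-2,2-dimethylchroman-6-yl)-3-(tosyloxy)acrylate; 8 resorcinol monobenzoate (3-hydroxyphenyl benzoate)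
Product: 9 methyl (E)-3-[3-(benzoyloxy)phenoxy]-2-(8-methoxy-2,2-dimethylchroman-6-yl)acrylate
Conditions: 8 (1.1 equiv), K2CO3 (1.5 equiv), MeCN, rt to 50 °C
Reagents that add atoms: none
Why: Nucleophilic vinylic substitution by addition–elimination: oxa-Michael addition of the phenoxide to the β-carbon, then loss of tosylate from the ester enolate, the aryloxy group settling trans to the ester as in β-alkoxyacrylates. Carbonate in an aprotic solvent is too weak a nucleophile to cleave the aryl benzoate.

Step 5
Reactants: 9 methyl (E)-3-[3-(benzoyloxy)phenoxy]-2-(8-methoxy-2,2-dimethylchroman-6-yl)acrylate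
Product: 10 (E)-3-(3-hydroxyphenoxy)-2-(8-methoxy-2,2-dimethylchroman-6-yl)acrylic acid
Conditions: LiOH·H2O (4 equiv), THF–H2O (3:1), rt to 40 °C; then 1 M HCl to pH 2–3, 0 °C
Reagents that add atoms: lithium hydroxide, [Li+].[OH-]
Why: Saponification by acyl–oxygen cleavage frees the phenol (fast) and the acid (slower) in one operation. The phenoxide formed first makes the enol ether more electron-rich and so protects the β-carbon from hydroxide, and the alcohol-free medium excludes alkoxide exchange at that carbon.

Step 6
Reactants: 10 (E)-3-(3-hydroxyphenoxy)-2-(8-methoxy-2,2-dimethylchroman-6-yl)acrylic acid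
Product: 12 7-hydroxy-3-(8-methoxy-2,2-dimethylchroman-6-yl)-4H-chromen-4-one, via Z-acid 11 (not isolated)
Conditions: P2O5–CH3SO3H (1:10 w/w), 0.1 M, rt to 50 °C; then ice–water
Reagents that add atoms: none
Why: P2O5 in CH3SO3H converts the carboxyl group into a mixed anhydride and from it an acylium-type electrophile, and it binds the water that is released. The same medium protonates the enol ether reversibly at the α-carbon (future C3), or at the carbonyl oxygen, which lowers the C2=C3 bond order; either way the E-acid 10 equilibrates with the Z-acid 11, the only isomer in which the acyl carbon can reach the aryloxy ring. In 11 the acyl carbon attacks the ring carbon that is ortho to the ether oxygen and para to the free hydroxyl, and loss of a proton from the arenium ion gives 12, so that all of 10 is drained through 11. The closest known reaction type is the acid-mediated cyclisation of 3-aryloxyacrylic acids to chromones, an intramolecular Friedel–Crafts acylation. Ring C closes in a six-membered mode, 6-endo-trig with respect to the arene π bond C4a=C8a and exo with respect to the acylium C≡O. No stereocentre is formed, and the alkene geometry of 10 disappears in the planar pyranone. The selectivity needed is positional, C4a against the carbon between the two oxygens: both are activated by the two oxygen atoms, but the latter is flanked on both sides while C4a has a free neighbour, and acylation para to a phenol hydroxyl is the intrinsically preferred mode; ring B cannot compete because closure onto it would give a four-membered ring. Ring D is saturated and offers no site for protonation, and the aryl methyl ether and the tertiary alkyl aryl ether are expected to hold at or below 50 °C.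

Step 7
Reactants: 12 7-hydroxy-3-(8-methoxy-2,2-dimethylchroman-6-yl)-4H-chromen-4-one
Product: 13 7-hydroxy-3-(8-methoxy-2,2-dimethyl-2H-chromen-6-yl)-4H-chromen-4-one
Conditions: DDQ (1.3 equiv), 1,4-dioxane, reflux
Reagents that add atoms: none
Why: Quinone dehydrogenation of a 2,2-dimethylchroman: DDQ abstracts hydride from benzylic C4', whose cation is stabilised by O1' through ring B, and loss of a C3' proton gives the styrenyl alkene. The quaternary C2' stops the oxidation at the 2H-chromene, and the electron-poor pyranone with its vinylogous-acid phenol is not expected to react.

## Compound list

1 | methyl homovanillate (methyl 2-(4-hydroxy-3-methoxyphenyl)acetate) | COC(=O)Cc1ccc(O)c(OC)c1 | starting material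
2 | isoprene (2-methylbuta-1,3-diene) | C=CC(C)=C | starting material
3 | methyl 2-[4-hydroxy-3-methoxy-5-(3-methylbut-2-en-1-yl)phenyl]acetate | COC(=O)Cc1cc(OC)c(O)c(CC=C(C)C)c1 | intermediate (not isolated)
4 | methyl 2-(8-methoxy-2,2-dimethylchroman-6-yl)acetate | COC(=O)Cc1cc(OC)c2OC(C)(C)CCc2c1 | intermediate
5 | methyl formate | COC=O | starting material
6 | methyl (Z)-3-hydroxy-2-(8-methoxy-2,2-dimethylchroman-6-yl)acrylate (enol tautomer of the α-formyl ester) | COC(=O)/C(=C\O)c1cc(OC)c2OC(C)(C)CCc2c1 | intermediate
7 | methyl (E)-2-(8-methoxy-2,2-dimethylchroman-6-yl)-3-(tosyloxy)acrylate | COC(=O)/C(=C/OS(=O)(=O)c1ccc(C)cc1)c1cc(OC)c2OC(C)(C)CCc2c1 | intermediate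
8 | resorcinol monobenzoate (3-hydroxyphenyl benzoate) | O=C(Oc1cccc(O)c1)c1ccccc1 | starting material
9 | methyl (E)-3-[3-(benzoyloxy)phenoxy]-2-(8-methoxy-2,2-dimethylchroman-6-yl)acrylate | COC(=O)/C(=C/Oc1cccc(OC(=O)c2ccccc2)c1)c1cc(OC)c2OC(C)(C)CCc2c1 | intermediate
10 | (E)-3-(3-hydroxyphenoxy)-2-(8-methoxy-2,2-dimethylchroman-6-yl)acrylic acid | OC(=O)/C(=C/Oc1cccc(O)c1)c1cc(OC)c2OC(C)(C)CCc2c1 | intermediate
11 | (Z)-3-(3-hydroxyphenoxy)-2-(8-methoxy-2,2-dimethylchroman-6-yl)acrylic acid | OC(=O)/C(=C\Oc1cccc(O)c1)c1cc(OC)c2OC(C)(C)CCc2c1 | intermediate (not isolated)
12 | 7-hydroxy-3-(8-methoxy-2,2-dimethylchroman-6-yl)-4H-chromen-4-one | COc1cc(-c2coc3cc(O)ccc3c2=O)cc2c1OC(C)(C)CC2 | intermediate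
13 | 7-hydroxy-3-(8-methoxy-2,2-dimethyl-2H-chromen-6-yl)-4H-chromen-4-one | COc1cc(-c2coc3cc(O)ccc3c2=O)cc2c1OC(C)(C)C=C2 | target

## Step count and least certain steps

Total step count: 7. Longest linear sequence: 7 steps (1 to 13); 2, 5 and 8 are purchased, so there is no convergent branch.

Step 6 (key step). The most likely failures are intermolecular acylation or C-sulfonylation of the electron-rich rings outrunning ring closure, and acid-mediated cleavage of the aryl vinyl ether before the E to Z equilibration delivers a reactive isomer. The fallback forms the same C4–C4a bond first and closes ring C afterwards; it sets out from 4 and comes back at 12. Saponification of 4 (NaOH, aqueous MeOH) should give 2-(8-methoxy-2,2-dimethylchroman-6-yl)acetic acid F1. Friedel–Crafts acylation of resorcinol A4 with F1 in BF3·OEt2 at about 85 °C should give the deoxybenzoin 1-(2,4-dihydroxyphenyl)-2-(8-methoxy-2,2-dimethylchroman-6-yl)ethan-1-one F2. DMF with CH3SO2Cl and BF3·OEt2 at about 70 °C should then formylate the benzylic carbon and close ring C to 12.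

Step 4. The phenoxide may attack the sulfonate at sulfur (sulfonyl transfer, returning the enol), and benzoyl transfer between phenoxides may scramble the protecting group. The fallback replaces the sulfonate by a leaving group that has only the carbon site; it sets out from 6 and comes back at 9. Treatment of 6 with oxalyl chloride and DMF (chloroiminium activation of the enol oxygen, CH2Cl2, 0 °C to rt) should give methyl 3-chloro-2-(8-methoxy-2,2-dimethylchroman-6-yl)acrylate F3. Its reaction with 8 and K2CO3 in MeCN should deliver 9 by the same addition–elimination.

Step 1. Alkylation may occur para to the methoxy group (ortho to the side chain), where no ring closure can follow; double prenylation and oligomerisation of the diene are further risks. The fallback fixes the regiochemistry by connectivity; it sets out from 1 and comes back at 4. O-Alkylation of 1 with 3-chloro-3-methylbut-1-yne (DBU, CuCl2 1 mol %, MeCN, 0 °C) should give methyl 2-[3-methoxy-4-(2-methylbut-3-yn-2-yloxy)phenyl]acetate F4. Heating in N,N-diethylaniline at about 190 °C (propargyl Claisen rearrangement, then oxa-6π closure) should give methyl 2-(8-methoxy-2,2-dimethyl-2H-chromen-6-yl)acetate F5. Hydrogenation (H2, Pd/C, EtOAc) should then give 4.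

Step 7. Hydride abstraction may stall because the carbon para to O1' carries the electron-poor enone, and the free phenol may be lost to oxidative coupling with the quinone. The fallback changes from hydride abstraction to radical bromination and elimination; it sets out from 12 and comes back at 13. Acetylation (Ac2O, pyridine) should give 3-(8-methoxy-2,2-dimethylchroman-6-yl)-4-oxo-4H-chromen-7-yl acetate F6. Benzylic bromination (NBS, AIBN, PhCF3, reflux) should give 3-(4-bromo-8-methoxy-2,2-dimethylchroman-6-yl)-4-oxo-4H-chromen-7-yl acetate F7. Elimination with DBU in toluene at 80 °C should give 3-(8-methoxy-2,2-dimethyl-2H-chromen-6-yl)-4-oxo-4H-chromen-7-yl acetate F8. Catalytic K2CO3 in MeOH at 0 °C should remove the acetate and give 13.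

## Further compounds

F1 | step 6 | 2-(8-methoxy-2,2-dimethylchroman-6-yl)acetic acid | COc1cc(CC(=O)O)cc2c1OC(C)(C)CC2
F2 | step 6 | 1-(2,4-dihydroxyphenyl)-2-(8-methoxy-2,2-dimethylchroman-6-yl)ethan-1-one | COc1cc(CC(=O)c2ccc(O)cc2O)cc2c1OC(C)(C)CC2
F3 | step 4 | methyl 3-chloro-2-(8-methoxy-2,2-dimethylchroman-6-yl)acrylate (mixture of E and Z isomers, geometry immaterial) | COC(=O)C(=CCl)c1cc(OC)c2OC(C)(C)CCc2c1
F4 | step 1 | methyl 2-[3-methoxy-4-(2-methylbut-3-yn-2-yloxy)phenyl]acetate | COC(=O)Cc1ccc(OC(C)(C)C#C)c(OC)c1
F5 | step 1 | methyl 2-(8-methoxy-2,2-dimethyl-2H-chromen-6-yl)acetate | COC(=O)Cc1cc(OC)c2OC(C)(C)C=Cc2c1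
F6 | step 7 | 3-(8-methoxy-2,2-dimethylchroman-6-yl)-4-oxo-4H-chromen-7-yl acetate | CC(=O)Oc1ccc2c(c1)occ(-c1cc(OC)c3OC(C)(C)CCc3c1)c2=O
F7 | step 7 | 3-(4-bromo-8-methoxy-2,2-dimethylchroman-6-yl)-4-oxo-4H-chromen-7-yl acetate (racemic) | CC(=O)Oc1ccc2c(c1)occ(-c1cc(OC)c3OC(C)(C)CC(Br)c3c1)c2=O
F8 | step 7 | 3-(8-methoxy-2,2-dimethyl-2H-chromen-6-yl)-4-oxo-4H-chromen-7-yl acetate | CC(=O)Oc1ccc2c(c1)occ(-c1cc(OC)c3OC(C)(C)C=Cc3c1)c2=O
A1 | alternative 1 | 2-hydroxy-4-(methoxymethoxy)benzaldehyde | COCOc1ccc(C=O)c(O)c1
A2 | alternative 1 | [(8-methoxy-2,2-dimethyl-2H-chromen-6-yl)ethynyl]trimethylsilane | COc1cc(C#C[Si](C)(C)C)cc2c1OC(C)(C)C=C2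
A3 | alternative 1 | 7-(methoxymethoxy)-3-(8-methoxy-2,2-dimethyl-2H-chromen-6-yl)-2-(trimethylsilyl)-4H-chromen-4-one | COCOc1ccc2c(c1)oc([Si](C)(C)C)c(-c1cc(OC)c3OC(C)(C)C=Cc3c1)c2=O
A4 | alternative 2 | resorcinol | Oc1cccc(O)c1
A5 | alternative 2 | homovanillic acid | COc1cc(CC(=O)O)ccc1O
A6 | alternative 2 | 1-(2,4-dihydroxyphenyl)-2-(4-hydroxy-3-methoxyphenyl)ethan-1-one | COc1cc(CC(=O)c2ccc(O)cc2O)ccc1O
A7 | alternative 2 | 7-hydroxy-3-(4-hydroxy-3-methoxyphenyl)-4H-chromen-4-one | COc1cc(-c2coc3cc(O)ccc3c2=O)ccc1O
A8 | alternative 3 | 7-(methoxymethoxy)-3-[3-methoxy-4-(2-methylbut-3-yn-2-yloxy)phenyl]-4H-chromen-4-one | COCOc1ccc2c(c1)occ(-c1ccc(OC(C)(C)C#C)c(OC)c1)c2=O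
A9 | alternative 3 | 7-(methoxymethoxy)-3-(8-methoxy-2,2-dimethyl-2H-chromen-6-yl)-4H-chromen-4-one | COCOc1ccc2c(c1)occ(-c1cc(OC)c3OC(C)(C)C=Cc3c1)c2=O
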